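The amounts came first: the catalyst charge was 9.52% of the starting material, and the reagent entered as a straight ramp.

all flasks: starting material 0.21 M; free catalyst 20 mM
- noon: reagent 0.35 M (fed, over 3.0 h); run made earlier
- flask: reagent 0.231 M (fed, over 3.0 h); time 3.0 h

- noon (time / min: target / %, starting material / %, open intermediate / %): 10.0: 0.4, 81.5, 16.3; 20.0: 0.9, 70.7, 25.6; 25.0: 1.6, 66.6, 28.6; 40.0: 4.2, 58.5, 34.5

(readings scatter by 0.3 percentage points)

1. the species in which most of what was charged as starting material, at 3.0 h sits (starting material / open intermediate / target)
2. the largest share itself, whichever of these holds it, in percent of the starting material charged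

- a reading or a percentage of open intermediate is of its free form alone

In the noon run, target climbed roughly with the square of time. I therefore took its rate as pseudo-first-order in reagent and integrated along the ramp. This gave target = κX, where the exposure X is the reagent charge times time squared, over twice the dosing time. The last noon reading, at an exposure of 93.3 M·s, gave κ, the target yield per unit exposure, as 4.50 × 10⁻⁴ M⁻¹ s⁻¹. At 25.0 min this predicted 1.64% against a reading of 1.6%. For the flask at 3.0 h, with an exposure of 1250 M·s, it gave 56.1%.

That step assumed unchanged catalyst, so it was the weak link. The balance gap was 2.80% at 20.0 min and 2.80% at 40.0 min, while open intermediate rose from 25.6% to 34.5%. I read the gap as material held on catalyst, so working catalyst had fallen to 0.742 of itself. That gave a decay constant λ of 0.00426 M⁻¹ s⁻¹ per unit exposure, a rough reading because the gap scatters by 0.52 percentage points. With κ decaying exponentially in exposure, the integral closed again: target levels off at the last noon reading plus κ/λ, or 14.8%. The flask's exposure was larger than 1/λ, so I took that plateau. I split the rest evenly between starting material and open intermediate, which put each near 42.6%, more than my plateau for target. That even split could not say which of the two led, so I committed to the share and to target not holding it.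

The forecast said target at 40%: “Target leads, but narrowly”.

The flask held 39.6% as starting material at 3.0 h, and its target, 25.1%, stood above my plateau, with spent catalyst at 89.9% of the catalyst charged.

    starting material + free catalyst ⇌ free catalyst + open intermediate (K = 1.40, k = 0.0210 M⁻¹ s⁻¹)
    reagent + free catalyst → spent catalyst (k = 0.00430 M⁻¹ s⁻¹)
    free catalyst + open intermediate ⇌ catalyst intermediate (K = 8.60 M⁻¹, k = 0.330 M⁻¹ s⁻¹)
    reagent + catalyst intermediate → free catalyst + target (k = 0.0200 M⁻¹ s⁻¹)

The neighbour charged with 0.058 M of reagent had an exposure of 313 M·s, for which κ gives 14.1%, and that neighbour held 12.0% of target at 3.00 h.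

The earlier runs and the new flask were computed with constants of no real substance, and the scatter is random.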